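**Retrosynthetic overview**
- The (E)-4-hydroxystyryl unit is cut by olefin cross-metathesis to a vinyl carbinol. The vinyl carbinol comes from Wittig methylenation of an α-hydroxy lactol.
- The α-hydroxy lactol comes from a cis-fused tetralin γ-lactone by convex-face enolate hydroxylation (sets the carbinol centre C1') and partial reduction.
- Key disconnection: the C1–C2 bond of the tetralin. The β-carbon of a tethered enal acts as a carbene-generated homoenolate nucleophile and adds to an aliphatic aldehyde, followed by lactonisation.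
- The enal-aldehyde comes from 6-bromoveratraldehyde by formyl-olefination and a Heck reaction with allyl alcohol.
- Ring order: the aromatic ring is bought; the carbocyclic ring and the temporary lactone ring form together in the key step; the lactone is opened at the end.

Assumption: the sense of induction of the aminoindanol-derived triazolium catalyst in step 3 is assigned by analogy; its antipode is equally available if the opposite lactone enantiomer forms.

Target structure check: 6,7-dimethoxytetralin; C1 (S) carries the side chain and is cis to the C2 (R) hydroxyl; the side-chain carbinol C1' is S; the three centres are all-syn along the chain; the alkene is E.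

**Step 1**
Reactants: 1 2-bromo-4,5-dimethoxybenzaldehyde; 2 (triphenylphosphoranylidene)acetaldehyde
Product: 3 (2E)-3-(2-bromo-4,5-dimethoxyphenyl)prop-2-enal
Conditions: 2 (1.1 equiv), toluene, 80 °C
Reagents that add atoms: (triphenylphosphoranylidene)acetaldehyde (compound 2), O=CC=P(c1ccccc1)(c1ccccc1)c1ccccc1
Why: Wittig olefination with the stabilised formyl ylide gives the E-enal, and using close to one equivalent limits a second olefination to the dienal.

**Step 2**
Reactants: 3 (2E)-3-(2-bromo-4,5-dimethoxyphenyl)prop-2-enal; 4 prop-2-en-1-ol (allyl alcohol)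
Product: 5 (2E)-3-[4,5-dimethoxy-2-(3-oxopropyl)phenyl]prop-2-enal
Conditions: 4 (1.5 equiv), Pd(OAc)2 (5 mol%), Bu4NCl, NaHCO3, DMF, 90 °C
Reagents that add atoms: prop-2-en-1-ol (compound 4), C=CCO
Why: Heck reaction under Jeffery conditions, in which the aryl–palladium species adds to the terminal alkene and β-hydride elimination toward the carbinol gives an enol that tautomerises to the 3-arylpropanal; the 1,2-disubstituted enal of 3 is a much poorer insertion partner.

**Step 3**
Reactants: 5 (2E)-3-[4,5-dimethoxy-2-(3-oxopropyl)phenyl]prop-2-enal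
Product: 6 (3aR,9bS)-7,8-dimethoxy-3a,4,5,9b-tetrahydronaphtho[2,1-b]furan-2(1H)-one
Conditions: (5aS,10bR)-2-mesityl-5a,10b-dihydro-4H,6H-indeno[2,1-b][1,2,4]triazolo[4,3-d][1,4]oxazin-2-ium chloride (10 mol%), DBU (10 mol%), THF, 25 °C
Reagents that add atoms: none
Why: Proposed new method: the N-mesityl triazolylidene adds to the enal to give a Breslow-type homoenolate whose benzylic β-carbon attacks the tethered aldehyde in a six-membered ring closure, and the resulting alkoxide acylates the acyl azolium to release the carbene and the cis-fused γ-lactone, so the catalyst-shielded face of the homoenolate sets C9b and the lactonisation requirement sets C3a cis to it; the closest known reaction type is the carbene-catalysed homoenolate annulation of enals with aldehydes to cis-γ-butyrolactones, here run intramolecularly.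

**Step 4**
Reactants: 6 (3aR,9bS)-7,8-dimethoxy-3a,4,5,9b-tetrahydronaphtho[2,1-b]furan-2(1H)-one; 7 trans-3-phenyl-2-(phenylsulfonyl)oxaziridine
Product: 9 (1R,3aR,9bR)-1-hydroxy-7,8-dimethoxy-3a,4,5,9b-tetrahydronaphtho[2,1-b]furan-2(1H)-one, via potassium enolate 8 (not isolated)
Conditions: KHMDS, THF, −78 °C; then 7, −78 °C; AcOH quench
Reagents that add atoms: trans-3-phenyl-2-(phenylsulfonyl)oxaziridine (compound 7), O=S(=O)(c1ccccc1)N1OC1c1ccccc1
Why: Davis enolate hydroxylation, in which the oxaziridine approaches the convex face of the cis-fused bicyclic enolate, anti to the aryl ring carbon on C9b, so the new hydroxyl is cis to H-9b (1R).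

**Step 5**
Reactants: 9 (1R,3aR,9bR)-1-hydroxy-7,8-dimethoxy-3a,4,5,9b-tetrahydronaphtho[2,1-b]furan-2(1H)-one
Product: 10 (1R,3aR,9bR)-7,8-dimethoxy-1,2,3a,4,5,9b-hexahydronaphtho[2,1-b]furan-1,2-diol (anomer mixture)
Conditions: DIBAL-H (2.5 equiv), CH2Cl2, −78 °C; aq. Rochelle salt
Reagents that add atoms: none
Why: DIBAL-H partial reduction of a lactone stops at the lactol because the tetrahedral aluminate is stable at −78 °C; one extra equivalent is consumed by the free hydroxyl and no stereocentre is touched.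

**Step 6**
Reactants: 10 (1R,3aR,9bR)-7,8-dimethoxy-1,2,3a,4,5,9b-hexahydronaphtho[2,1-b]furan-1,2-diol; 11 methyltriphenylphosphonium bromide
Product: 12 (1S,2R)-1-[(1S)-1-hydroxyprop-2-en-1-yl]-6,7-dimethoxy-1,2,3,4-tetrahydronaphthalen-2-ol
Conditions: 11 (4 equiv), KOtBu (4 equiv), THF, 0 °C; then 10, 0 to 25 °C
Reagents that add atoms: methyltriphenylphosphonium bromide (compound 11), C[P+](c1ccccc1)(c1ccccc1)c1ccccc1.[Br-]
Why: Wittig methylenation of a lactol through its open hydroxy-aldehyde form, as in sugar lactol chemistry; the adjacent alkoxide disfavours enolisation so C1' is kept, and the lactol oxygen is released as the C2 hydroxyl.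

**Step 7**
Reactants: 12 (1S,2R)-1-[(1S)-1-hydroxyprop-2-en-1-yl]-6,7-dimethoxy-1,2,3,4-tetrahydronaphthalen-2-ol; 13 4-ethenylphenyl acetate (4-acetoxystyrene)
Product: 15 (1S,2R)-1-[(1S,2E)-1-hydroxy-3-(4-hydroxyphenyl)prop-2-en-1-yl]-6,7-dimethoxy-1,2,3,4-tetrahydronaphthalen-2-ol, via aryl acetate 14 (not isolated)
Conditions: 13 (4 equiv), second-generation Hoveyda–Grubbs catalyst (5 mol%), 1,4-benzoquinone (10 mol%), CH2Cl2, 40 °C; then K2CO3 (cat.), MeOH, 25 °C
Reagents that add atoms: 4-ethenylphenyl acetate (compound 13), CC(=O)Oc1ccc(C=C)cc1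
Why: Olefin cross-metathesis of a secondary allylic alcohol with a styrene gives the E-alkene under thermodynamic control (benzoquinone suppresses isomerisation of the allylic alcohol by ruthenium hydrides), and methanolysis of the labile aryl acetate in the same flask frees the phenol.

**Compound list**
1 | 2-bromo-4,5-dimethoxybenzaldehyde (6-bromoveratraldehyde) | COc1cc(Br)c(C=O)cc1OC | starting material
2 | (triphenylphosphoranylidene)acetaldehyde | O=CC=P(c1ccccc1)(c1ccccc1)c1ccccc1 | starting material
3 | (2E)-3-(2-bromo-4,5-dimethoxyphenyl)prop-2-enal | COc1cc(Br)c(/C=C/C=O)cc1OC | intermediate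
4 | prop-2-en-1-ol (allyl alcohol) | C=CCO | starting material
5 | (2E)-3-[4,5-dimethoxy-2-(3-oxopropyl)phenyl]prop-2-enal | COc1cc(CCC=O)c(/C=C/C=O)cc1OC | intermediate
6 | (3aR,9bS)-7,8-dimethoxy-3a,4,5,9b-tetrahydronaphtho[2,1-b]furan-2(1H)-one (cis-fused γ-lactone; lactone O on tetralin C2, lactone CH2 on tetralin C1) | COc1cc2c(cc1OC)[C@H](CC3=O)[C@H](O3)CC2 | intermediate
7 | trans-3-phenyl-2-(phenylsulfonyl)oxaziridine (Davis oxaziridine, racemic) | O=S(=O)(c1ccccc1)N1OC1c1ccccc1 | starting material
8 | potassium (3aR,9bS)-7,8-dimethoxy-3a,4,5,9b-tetrahydronaphtho[2,1-b]furan-2-olate (lactone enolate, formed in the flask in step 4) | COc1cc2c(cc1OC)[C@H](C=C3[O-])[C@H](O3)CC2.[K+] | intermediate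
9 | (1R,3aR,9bR)-1-hydroxy-7,8-dimethoxy-3a,4,5,9b-tetrahydronaphtho[2,1-b]furan-2(1H)-one (hydroxyl cis to H-9b) | COc1cc2c(cc1OC)[C@H]([C@@H](O)C3=O)[C@H](O3)CC2 | intermediate
10 | (1R,3aR,9bR)-7,8-dimethoxy-1,2,3a,4,5,9b-hexahydronaphtho[2,1-b]furan-1,2-diol (lactol, anomer mixture) | COc1cc2c(cc1OC)[C@H]([C@@H](O)C3O)[C@H](O3)CC2 | intermediate
11 | methyltriphenylphosphonium bromide | C[P+](c1ccccc1)(c1ccccc1)c1ccccc1.[Br-] | starting material
12 | (1S,2R)-1-[(1S)-1-hydroxyprop-2-en-1-yl]-6,7-dimethoxy-1,2,3,4-tetrahydronaphthalen-2-ol | COc1cc2c(cc1OC)[C@H]([C@@H](O)C=C)[C@H](O)CC2 | intermediate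
13 | 4-ethenylphenyl acetate (4-acetoxystyrene) | CC(=O)Oc1ccc(C=C)cc1 | starting material
14 | 4-[(1E,3S)-3-hydroxy-3-[(1S,2R)-2-hydroxy-6,7-dimethoxy-1,2,3,4-tetrahydronaphthalen-1-yl]prop-1-en-1-yl]phenyl acetate (formed in the flask in step 7) | COc1cc2c(cc1OC)[C@H]([C@@H](O)/C=C/c1ccc(OC(C)=O)cc1)[C@H](O)CC2 | intermediate
15 | (1S,2R)-1-[(1S,2E)-1-hydroxy-3-(4-hydroxyphenyl)prop-2-en-1-yl]-6,7-dimethoxy-1,2,3,4-tetrahydronaphthalen-2-ol | COc1cc2c(cc1OC)[C@H]([C@@H](O)/C=C/c1ccc(O)cc1)[C@H](O)CC2 | target

**Totals**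
Total step count: 7. Longest linear sequence: 7.

**Steps most likely to fail, with fallbacks**

Step 3 (key annulation). The aliphatic aldehyde may form its own acyl-anion intermediate and undergo a Stetter closure onto the enal, base may trigger an intramolecular Michael addition, or selectivity may be low. The fallback sets out from compound 1 and comes back at compound 6. Wittig reaction of 1 with methyl (triphenylphosphoranylidene)acetate gives methyl (2E)-3-(2-bromo-4,5-dimethoxyphenyl)prop-2-enoate F1. Heck reaction of F1 with allyl alcohol 4 under the step 2 conditions gives methyl (2E)-3-[4,5-dimethoxy-2-(3-oxopropyl)phenyl]prop-2-enoate F2. An intramolecular Stetter reaction of F2 (achiral triazolium salt, Et3N, toluene) joins the aldehyde carbon as an acyl anion to the enoate β-carbon and gives racemic, configurationally labile methyl 2-(6,7-dimethoxy-2-oxo-1,2,3,4-tetrahydronaphthalen-1-yl)acetate F3. Asymmetric transfer hydrogenation with dynamic kinetic resolution, using RuCl(p-cymene)(TsDPEN) of the enantiomeric series that delivers the 2R carbinol with HCO2H/Et3N, gives methyl 2-[(1S,2R)-2-hydroxy-6,7-dimethoxy-1,2,3,4-tetrahydronaphthalen-1-yl]acetate F4. F4 lactonises with catalytic TsOH to lactone 6.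

Step 2 (Heck reaction). The aryl bromide is para to a methoxy group and may react slowly, and dialdehyde 5 may not survive hot basic conditions. The fallback sets out from compound 3 and comes back at compound 5. Negishi coupling of 3 with commercial [2-(1,3-dioxolan-2-yl)ethyl]zinc bromide (PdCl2(dppf), THF, 40 °C) gives (2E)-3-{2-[2-(1,3-dioxolan-2-yl)ethyl]-4,5-dimethoxyphenyl}prop-2-enal F5. Mild hydrolysis of the acetal in F5 (aq. HCl, THF, 25 °C) gives 5.

Step 6 (methylenation of the α-hydroxy lactol). The strongly basic ylide may epimerise C1' or fail to engage the lactol. The fallback sets out from compound 10 and comes back at target 15, bypassing compound 12 and step 7. Non-basic Takai olefination of 10 (CrCl2, CHI3, THF, 0 to 25 °C) gives (1S,2R)-1-[(1R,2E)-1-hydroxy-3-iodoprop-2-en-1-yl]-6,7-dimethoxy-1,2,3,4-tetrahydronaphthalen-2-ol F6; the changed descriptor at the carbinol reflects only the priority of iodine. Suzuki–Miyaura coupling of F6 with 4-hydroxyphenylboronic acid (Pd(PPh3)4, K2CO3, dioxane/water, 60 °C) gives 15 with the E geometry retained.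

**Further compounds**
F1 | step 3 | methyl (2E)-3-(2-bromo-4,5-dimethoxyphenyl)prop-2-enoate | COC(=O)/C=C/c1cc(OC)c(OC)cc1Br
F2 | step 3 | methyl (2E)-3-[4,5-dimethoxy-2-(3-oxopropyl)phenyl]prop-2-enoate | COC(=O)/C=C/c1cc(OC)c(OC)cc1CCC=O
F3 | step 3 | methyl 2-(6,7-dimethoxy-2-oxo-1,2,3,4-tetrahydronaphthalen-1-yl)acetate (racemic) | COC(=O)CC1C(=O)CCc2cc(OC)c(OC)cc12
F4 | step 3 | methyl 2-[(1S,2R)-2-hydroxy-6,7-dimethoxy-1,2,3,4-tetrahydronaphthalen-1-yl]acetate | COc1cc2c(cc1OC)[C@H](CC(=O)OC)[C@H](O)CC2
F5 | step 2 | (2E)-3-{2-[2-(1,3-dioxolan-2-yl)ethyl]-4,5-dimethoxyphenyl}prop-2-enal | O=C/C=C/c1cc(OC)c(OC)cc1CCC1OCCO1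
F6 | step 6 | (1S,2R)-1-[(1R,2E)-1-hydroxy-3-iodoprop-2-en-1-yl]-6,7-dimethoxy-1,2,3,4-tetrahydronaphthalen-2-ol | COc1cc2c(cc1OC)[C@H]([C@@H](O)/C=C/I)[C@H](O)CC2
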